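A direct plan would build a fully substituted cyclopentanone by successive conjugate additions and then enlarge it by two carbons.
The 3-methylcyclopentenone A1 would take a second cuprate to give the quaternary ketone A2; its pyrrolidine enamine A3 would react with methyl propiolate A4 to give the ring-enlarged amino diene ester A5, to be trimmed to the silyl-protected hydroxymethyl enone A6 before enol ester and hydroperoxide work.
Weak step 1, the ring enlargement of A3 with A4: it would depend on the less substituted enamine of a crowded ketone and on opening of a strained aminocyclobutene, and would build the only ring late, on material that already carries all three ring stereocentres.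
Weak step 2, the cuprate addition to A1 that creates the quaternary centre: only the one neighbouring alkenyl group would bias the face, and a methyl addition/dehydrogenation detour would be spent just to make A1.
Weak step 3, the passage from A5 to A6 (hydrolysis, enol silylation, hydride reduction, silylation, hydrolysis): five operations that would form no bond of the skeleton.

**Retrosynthetic overview**
Ring numbering used below: C1 (C=O), C2 (bears CH2OH), C3, C4, C5 (quaternary), C6 (enol ester arm), C7 (2-oxopropyl arm).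
The cycloheptenone ring is cut at C1–C2 and C5–C6: a rhodium vinylcarbenoid (C1, C7, C6, with the C6 arm as an acetal) and a Z-configured triene (C2 to C5 with the complete, already oxygenated side chain) would be joined by asymmetric cyclopropanation and Cope rearrangement, a formal (4+3) cycloaddition that closes the only ring and sets the vicinal C5 (quaternary)/C6 pair in one operation from the two alkene geometries.
C7 would be relayed from C6 by enolate alkylation; the carboxylate left on C1 would become the ketone by Curtius degradation; the CH2OH on C2 would come from one Morita–Baylis–Hillman reaction; the side-chain carbinol would be set by Shi epoxidation in the first step.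
So the ring is made from acyclic pieces (no enlargement of a crowded cyclopentanone), C5 is set by a stereospecific sigmatropic shift (no face-selective cuprate addition), and the hydroxymethyl enone needs no redox detour.

Key step: step 8

Remark: the facial sense assumed for Rh2(R-DOSP)4 is the one established for aryl- and vinyldiazoacetates with terminal alkenes; should a test reaction show the opposite sense, Rh2(S-DOSP)4 would be used.

Step 1
Reactants: 1 5-bromo-2-methylpent-2-ene
Product: 2 (R)-3-(2-bromoethyl)-2,2-dimethyloxirane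
Conditions: D-fructose-derived Shi ketone (0.3 equiv), Oxone, K2CO3, Bu4NHSO4, MeCN–CH2(OMe)2–aq. Na2B4O7 buffer (pH 10.5), 0 °C
Reagents that add atoms: Oxone (potassium peroxymonosulfate), [K+].[O-]S(=O)(=O)OO
Why: Shi asymmetric epoxidation, in which the dioxirane of the chiral ketone should transfer oxygen to the trisubstituted alkene through the spiro transition state and set the (R) carbinol carbon (the later hydroperoxide carbon) by catalyst control, the primary bromide being inert at this pH and temperature.

Step 2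
Reactants: 2 (R)-3-(2-bromoethyl)-2,2-dimethyloxirane
Product: 3 (R)-1-bromo-4-methylpent-4-en-3-ol
Conditions: Et2Al(TMP) (3 equiv; from n-BuLi, 2,2,6,6-tetramethylpiperidine and Et2AlCl), toluene, 0 °C; aq. potassium sodium tartrate
Reagents that add atoms: none
Why: Yamamoto isomerisation of a trisubstituted epoxide with a diethylaluminium amide, in which syn removal of a methyl proton through a cyclic transition state opens only the C–O bond at the tertiary carbon, so the secondary C–O bond and its (R) configuration are kept and the isopropenyl group is formed.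

Step 3
Reactants: 3 (R)-1-bromo-4-methylpent-4-en-3-ol
Product: 4 {[(3R)-1-bromo-4-methylpent-4-en-3-yl]oxy}triethylsilane
Conditions: Et3SiCl, imidazole, CH2Cl2, 0 → 23 °C
Reagents that add atoms: chlorotriethylsilane, CC[Si](Cl)(CC)CC
Why: Standard silylation of a secondary allylic alcohol, the triethylsilyl ether being chosen because it should survive the organometallic, carbenoid, basic and enolate steps and is later cleaved by mild acid beside a triisopropylsilyl ether.

Step 4
Reactants: 4 {[(3R)-1-bromo-4-methylpent-4-en-3-yl]oxy}triethylsilane; 5 propyne; 6 vinyl bromide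
Product: 10 triethyl{[(3R,6Z)-2,6-dimethylnona-1,6,8-trien-3-yl]oxy}silane, via Grignard reagent 7 (not isolated), via alkenylcopper 8 (not isolated), via alkenylzinc bromide 9 (not isolated)
Conditions: 4, Mg, Et2O; CuBr·SMe2 (1 equiv), Et2O–Me2S, −45 °C; 5, −25 °C; then ZnBr2, Pd(PPh3)4 (5 mol %), 6, THF, −20 → 23 °C
Reagents that add atoms: none
Why: Normant carbocupration followed by palladium-catalysed (Negishi-type) coupling, in which syn addition of the alkylcopper to propyne places the alkyl chain cis to the metal and the coupling with vinyl bromide proceeds with retention, so the Z geometry of the future C4=C5 bond (chain cis to the vinyl group) is fixed by the mechanism.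

Step 5
Reactants: 11 3,3-diethoxypropan-1-ol
Product: 12 3,3-diethoxypropanal
Conditions: Dess–Martin periodinane, pyridine, CH2Cl2, 0 → 23 °C
Reagents that add atoms: none
Why: Dess–Martin oxidation of a primary alcohol under pyridine buffering, which should keep the sensitive β,β-dialkoxy aldehyde from losing ethanol.

Step 6
Reactants: 12 3,3-diethoxypropanal; 13 ethyl diazoacetate
Product: 15 ethyl 2-diazo-5,5-diethoxy-3-hydroxypentanoate (racemic), via ethyl lithiodiazoacetate 14 (not isolated)
Conditions: 13, LDA, THF, −78 °C; then 12, −78 °C; AcOH quench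
Reagents that add atoms: none
Why: Aldol-type addition of ethyl lithiodiazoacetate to an aldehyde at −78 °C, fast enough to outrun enolisation and β-elimination of the dialkoxy aldehyde, the racemic carbinol centre being removed in the next step.

Step 7
Reactants: 15 ethyl 2-diazo-5,5-diethoxy-3-hydroxypentanoate
Product: 16 ethyl (E)-2-diazo-5,5-diethoxypent-3-enoate
Conditions: POCl3, Et3N, CH2Cl2, 0 °C; used at once
Reagents that add atoms: none
Why: Dehydration of a β-hydroxy-α-diazo ester with POCl3 and Et3N, the standard entry to vinyldiazoacetates, which should give the E alkene by elimination of the dichlorophosphate from the less hindered conformer.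

Step 8
Reactants: 10 triethyl{[(3R,6Z)-2,6-dimethylnona-1,6,8-trien-3-yl]oxy}silane; 16 ethyl (E)-2-diazo-5,5-diethoxypent-3-enoate
Product: 18 ethyl (3S,4S)-3-(diethoxymethyl)-4-methyl-4-[(3R)-4-methyl-3-(triethylsilyloxy)pent-4-enyl]cyclohepta-1,5-diene-1-carboxylate, via cis-divinylcyclopropane 17 (not isolated)
Conditions: Rh2(R-DOSP)4 (1 mol %), pentane, slow addition of 16 to 10, −78 → 23 °C; then toluene, 110–130 °C
Reagents that add atoms: none
Why: Tandem cyclopropanation/Cope rearrangement (formal (4+3) cycloaddition of a rhodium vinylcarbenoid with a diene): the donor/acceptor carbenoid from 16 should cyclopropanate only the terminal, monosubstituted double bond of the diene unit of 10 (forming C1–C2 and C1–C3), with its alkenyl group cis to the dienyl residue, to give the cis-divinylcyclopropane 17. The closest known reaction type is the Rh2(DOSP)4-catalysed asymmetric (4+3) annulation of vinyldiazoacetates with 1,3-dienes, including dienes with a fully substituted terminus whose divinylcyclopropanes need heating. On warming, 17 should undergo the concerted [3,3] shift through the boat transition state, in which the cyclopropane bond C1–C3 breaks and the bond C5–C6 forms, so the seven-membered ring is closed by enlargement of the three-membered ring and not by end-to-end cyclisation. The two stereocentres follow from the two alkene geometries: the E substituents on C6 (acetal carbon) and on C5 (methyl) point away from the ring in the boat and end up cis, the Z-placed chain on C5 ends up trans to the acetal, and the absolute sense is relayed from the cyclopropane centres set by the chiral catalyst. The step needs chemoselectivity between the diene terminus and the isopropenyl group (secured by conjugation of the former and by the bulky allylic silyloxy branch of the latter) and a Z-configured C4=C5 bond (secured by the syn carbocupration of step 4).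

Step 9
Reactants: 18 cycloheptadiene ethyl ester
Product: 19 (3S,4S)-3-(diethoxymethyl)-4-methyl-4-[(3R)-4-methyl-3-(triethylsilyloxy)pent-4-enyl]cyclohepta-1,5-diene-1-carboxylic acid
Conditions: LiOH·H2O, THF–MeOH–H2O, 40 °C; then AcOH to pH 5, 0 °C
Reagents that add atoms: lithium hydroxide, [Li+].[OH-]
Why: Saponification of an ethyl ester, the triethylsilyl ether and the diethyl acetal being stable to aqueous hydroxide and to the brief acetic acid neutralisation.

Step 10
Reactants: 19 cycloheptadiene carboxylic acid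
Product: 23 (5S,6S)-6-(diethoxymethyl)-5-methyl-5-[(3R)-4-methyl-3-(triethylsilyloxy)pent-4-enyl]cyclohept-2-en-1-one, via acyl azide 20 (not isolated), via vinyl isocyanate 21 (not isolated), via cyclohept-3-enone 22 (not isolated)
Conditions: (PhO)2P(O)N3, Et3N, toluene, 0 → 23 °C, then 85 °C; then 2 M aq. NaOH–THF, 23 °C; then DBU (0.2 equiv), THF, 23 °C
Reagents that add atoms: water, O
Why: Curtius degradation of an α,β-unsaturated acid to a ketone, in which the acyl azide rearranges to the vinyl isocyanate, hydrolysis gives the enamine and then the C1 ketone, and base then moves the C3=C4 bond into conjugation, no stereocentre being touched.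

Step 11
Reactants: 23 cyclohept-2-enone
Product: 24 (5S,6S)-6-(diethoxymethyl)-2-(hydroxymethyl)-5-methyl-5-[(3R)-4-methyl-3-(triethylsilyloxy)pent-4-enyl]cyclohept-2-en-1-one
Conditions: 37% aq. CH2O (5 equiv), DMAP (0.5 equiv), THF–H2O, 23 °C
Reagents that add atoms: formaldehyde, C=O
Why: Morita–Baylis–Hillman reaction of a cyclic enone with formaldehyde, in which DMAP adds to C3, the enolate is hydroxymethylated at C2 and the catalyst is expelled, so the 2-(hydroxymethyl)enone arises in one step and any unconjugated ketone left from step 10 is drained through the enone equilibrium.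

Step 12
Reactants: 24 hydroxymethyl enone
Product: 25 (5S,6S)-6-(diethoxymethyl)-5-methyl-5-[(3R)-4-methyl-3-(triethylsilyloxy)pent-4-enyl]-2-{[tri(propan-2-yl)silyloxy]methyl}cyclohept-2-en-1-one
Conditions: i-Pr3SiCl, imidazole, DMF, 0 → 23 °C
Reagents that add atoms: chlorotri(propan-2-yl)silane, CC(C)[Si](Cl)(C(C)C)C(C)C
Why: Silylation of the primary allylic alcohol, needed so that only the side-chain hydroxyl is free in step 17, the triisopropylsilyl ether withstanding the mild acid of step 14.

Step 13
Reactants: 25 silyl-protected enone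
Product: 27 (5S,6S,7S)-6-(diethoxymethyl)-5-methyl-5-[(3R)-4-methyl-3-(triethylsilyloxy)pent-4-enyl]-7-(prop-2-ynyl)-2-{[tri(propan-2-yl)silyloxy]methyl}cyclohept-2-en-1-one, via lithium enolate 26 (not isolated)
Conditions: LDA (1.1 equiv), THF, −78 °C; DMPU, propargyl bromide, −78 → −40 °C; aq. NH4Cl
Reagents that add atoms: propargyl bromide, C#CCBr
Why: Kinetic α′-deprotonation of a 2-substituted enone with LDA and alkylation of the cross-conjugated enolate, the propargyl group entering C7 anti to the acetal-bearing substituent on C6 to give the 6,7-trans (7S) arrangement, which is also the thermodynamically preferred one.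

Step 14
Reactants: 27 propargyl ketone
Product: 29 (5S,6S,7S)-6-formyl-5-[(3R)-3-hydroxy-4-methylpent-4-enyl]-5-methyl-7-(2-oxopropyl)-2-{[tri(propan-2-yl)silyloxy]methyl}cyclohept-2-en-1-one, via methyl ketone acetal 28 (not isolated)
Conditions: Ph3PAuNTf2 (3 mol %), 1,4-dioxane–H2O, 50 °C; then PPTS (0.3 equiv), acetone–H2O, 40 °C; used at once
Reagents that add atoms: water, O
Why: Gold-catalysed Markovnikov hydration of the terminal alkyne (assisted by 5-exo-dig participation of the C1 carbonyl) gives the methyl ketone, and mild aqueous acid then hydrolyses the diethyl acetal and the triethylsilyl ether while the triisopropylsilyl ether stays.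

Step 15
Reactants: 29 keto aldehyde
Product: 30 (5S,6R,7S)-5-[(3R)-3-hydroxy-4-methylpent-4-enyl]-6-[(E)-2-iodoethenyl]-5-methyl-7-(2-oxopropyl)-2-{[tri(propan-2-yl)silyloxy]methyl}cyclohept-2-en-1-one
Conditions: CrCl2 (6 equiv), CHI3 (2 equiv), THF–1,4-dioxane (1:6), 0 → 23 °C
Reagents that add atoms: iodoform, IC(I)I
Why: Takai olefination, in which the geminal dichromium species from CHI3 and CrCl2 adds only to the aldehyde and gives the E alkenyl iodide under non-basic conditions that should not epimerise C6 or touch the ketones and the free alcohol.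

Step 16
Reactants: 30 alkenyl iodide; 31 3-methylbut-2-enoic acid
Product: 33 (E)-2-{(1S,2S,7S)-7-[(3R)-3-hydroxy-4-methylpent-4-enyl]-7-methyl-3-oxo-2-(2-oxopropyl)-4-{[tri(propan-2-yl)silyloxy]methyl}cyclohept-4-en-1-yl}ethenyl 3-methylbut-2-enoate, via cesium 3-methylbut-2-enoate 32 (not isolated)
Conditions: 31, Cs2CO3 (0.5 equiv per 31), toluene, 23 °C; then 30, CuI (20 mol %), 1,10-phenanthroline (40 mol %), 80 °C
Reagents that add atoms: none
Why: Copper-catalysed Ullmann-type coupling of an alkenyl iodide with a carboxylate, which is stereoretentive, and with the preformed cesium carboxylate as the only base the free secondary alcohol and the 1,4-diketone should be spared.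

Step 17
Reactants: 33 (R)-allylic alcohol
Product: 35 (E)-2-{(1S,2S,7S)-7-[(3S)-3-hydroperoxy-4-methylpent-4-enyl]-7-methyl-3-oxo-2-(2-oxopropyl)-4-{[tri(propan-2-yl)silyloxy]methyl}cyclohept-4-en-1-yl}ethenyl 3-methylbut-2-enoate, via allylic mesylate 34 (not isolated)
Conditions: Ms2O, Et3N (1.1 equiv each), CH2Cl2, −40 °C; then anhydrous H2O2 in Et2O (excess), 2,6-lutidine, −40 → 0 °C
Reagents that add atoms: hydrogen peroxide, OO
Why: Sulfonate perhydrolysis, in which the secondary allylic mesylate is displaced by hydrogen peroxide in an SN2 reaction with inversion, (R) to (S), at low temperature and without nucleophilic halide, the precedent being the conversion of allylic mesylates of hydroxy fatty acids into hydroperoxides.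

Step 18
Reactants: 35 silyl-protected hydroperoxide
Product: 36 CNP0216745.1, (E)-2-{(1S,2S,7S)-7-[(3S)-3-hydroperoxy-4-methylpent-4-enyl]-4-(hydroxymethyl)-7-methyl-3-oxo-2-(2-oxopropyl)cyclohept-4-en-1-yl}ethenyl 3-methylbut-2-enoate
Conditions: HF·pyridine, pyridine, THF, 0 → 23 °C
Reagents that add atoms: none
Why: Fluoride-mediated cleavage of the primary triisopropylsilyl ether under pyridine buffering, conditions that should leave the hydroperoxide and the enol ester intact.

**Compound list**
1 | 5-bromo-2-methylpent-2-ene | CC(C)=CCCBr | starting material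
2 | (R)-3-(2-bromoethyl)-2,2-dimethyloxirane | CC1(C)O[C@@H]1CCBr | intermediate
3 | (R)-1-bromo-4-methylpent-4-en-3-ol | C=C(C)[C@H](O)CCBr | intermediate
4 | {[(3R)-1-bromo-4-methylpent-4-en-3-yl]oxy}triethylsilane | C=C(C)[C@H](O[Si](CC)(CC)CC)CCBr | intermediate
5 | propyne | CC#C | starting material
6 | vinyl bromide | C=CBr | starting material
7 | (3R)-4-methyl-3-(triethylsilyloxy)pent-4-enylmagnesium bromide | C=C(C)[C@H](O[Si](CC)(CC)CC)CC[Mg]Br | intermediate
8 | [(1Z,5R)-2,6-dimethyl-5-(triethylsilyloxy)hepta-1,6-dienyl]copper | C=C(C)[C@H](O[Si](CC)(CC)CC)CC/C(C)=C\[Cu] | intermediate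
9 | [(1Z,5R)-2,6-dimethyl-5-(triethylsilyloxy)hepta-1,6-dienyl]zinc bromide | C=C(C)[C@H](O[Si](CC)(CC)CC)CC/C(C)=C\[Zn]Br | intermediate
10 | triethyl{[(3R,6Z)-2,6-dimethylnona-1,6,8-trien-3-yl]oxy}silane | C=C(C)[C@H](O[Si](CC)(CC)CC)CC/C(C)=C\C=C | intermediate
11 | 3,3-diethoxypropan-1-ol | CCOC(CCO)OCC | starting material
12 | 3,3-diethoxypropanal | CCOC(CC=O)OCC | intermediate
13 | ethyl diazoacetate | CCOC(=O)C=[N+]=[N-] | starting material
14 | ethyl lithiodiazoacetate | CCOC(=O)C([Li])=[N+]=[N-] | intermediate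
15 | ethyl 2-diazo-5,5-diethoxy-3-hydroxypentanoate (racemic) | CCOC(=O)C(=[N+]=[N-])C(O)CC(OCC)OCC | intermediate
16 | ethyl (E)-2-diazo-5,5-diethoxypent-3-enoate | CCOC(=O)C(=[N+]=[N-])/C=C/C(OCC)OCC | intermediate
17 | ethyl (1R,2R)-1-[(E)-3,3-diethoxyprop-1-enyl]-2-[(1Z,5R)-2,6-dimethyl-5-(triethylsilyloxy)hepta-1,6-dienyl]cyclopropane-1-carboxylate | CCOC(=O)[C@@]1(/C=C/C(OCC)OCC)C[C@@H]1/C=C(/C)CC[C@@H](O[Si](CC)(CC)CC)C(C)=C | intermediate
18 | ethyl (3S,4S)-3-(diethoxymethyl)-4-methyl-4-[(3R)-4-methyl-3-(triethylsilyloxy)pent-4-enyl]cyclohepta-1,5-diene-1-carboxylate | C=C(C)[C@@H](CC[C@@]1(C)C=CCC(C(=O)OCC)=C[C@@H]1C(OCC)OCC)O[Si](CC)(CC)CC | intermediate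
19 | (3S,4S)-3-(diethoxymethyl)-4-methyl-4-[(3R)-4-methyl-3-(triethylsilyloxy)pent-4-enyl]cyclohepta-1,5-diene-1-carboxylic acid | C=C(C)[C@@H](CC[C@@]1(C)C=CCC(C(=O)O)=C[C@@H]1C(OCC)OCC)O[Si](CC)(CC)CC | intermediate
20 | acyl azide of 19 | C=C(C)[C@@H](CC[C@@]1(C)C=CCC(C(=O)N=[N+]=[N-])=C[C@@H]1C(OCC)OCC)O[Si](CC)(CC)CC | intermediate
21 | vinyl isocyanate (N=C=O on C1 in place of the carboxyl group of 19) | C=C(C)[C@@H](CC[C@@]1(C)C=CCC(N=C=O)=C[C@@H]1C(OCC)OCC)O[Si](CC)(CC)CC | intermediate
22 | (5S,6S)-6-(diethoxymethyl)-5-methyl-5-[(3R)-4-methyl-3-(triethylsilyloxy)pent-4-enyl]cyclohept-3-en-1-one | C=C(C)[C@@H](CC[C@@]1(C)C=CCC(=O)C[C@@H]1C(OCC)OCC)O[Si](CC)(CC)CC | intermediate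
23 | (5S,6S)-6-(diethoxymethyl)-5-methyl-5-[(3R)-4-methyl-3-(triethylsilyloxy)pent-4-enyl]cyclohept-2-en-1-one | C=C(C)[C@@H](CC[C@@]1(C)CC=CC(=O)C[C@@H]1C(OCC)OCC)O[Si](CC)(CC)CC | intermediate
24 | (5S,6S)-6-(diethoxymethyl)-2-(hydroxymethyl)-5-methyl-5-[(3R)-4-methyl-3-(triethylsilyloxy)pent-4-enyl]cyclohept-2-en-1-one | C=C(C)[C@@H](CC[C@@]1(C)CC=C(CO)C(=O)C[C@@H]1C(OCC)OCC)O[Si](CC)(CC)CC | intermediate
25 | (5S,6S)-6-(diethoxymethyl)-5-methyl-5-[(3R)-4-methyl-3-(triethylsilyloxy)pent-4-enyl]-2-{[tri(propan-2-yl)silyloxy]methyl}cyclohept-2-en-1-one | C=C(C)[C@@H](CC[C@@]1(C)CC=C(CO[Si](C(C)C)(C(C)C)C(C)C)C(=O)C[C@@H]1C(OCC)OCC)O[Si](CC)(CC)CC | intermediate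
26 | lithium C1=C7 enolate of 25 | C=C(C)[C@@H](CC[C@@]1(C)CC=C(CO[Si](C(C)C)(C(C)C)C(C)C)C(O[Li])=C[C@@H]1C(OCC)OCC)O[Si](CC)(CC)CC | intermediate
27 | (5S,6S,7S)-6-(diethoxymethyl)-5-methyl-5-[(3R)-4-methyl-3-(triethylsilyloxy)pent-4-enyl]-7-(prop-2-ynyl)-2-{[tri(propan-2-yl)silyloxy]methyl}cyclohept-2-en-1-one | C=C(C)[C@@H](CC[C@@]1(C)CC=C(CO[Si](C(C)C)(C(C)C)C(C)C)C(=O)[C@@H](CC#C)[C@@H]1C(OCC)OCC)O[Si](CC)(CC)CC | intermediate
28 | (5S,6S,7S)-6-(diethoxymethyl)-5-methyl-5-[(3R)-4-methyl-3-(triethylsilyloxy)pent-4-enyl]-7-(2-oxopropyl)-2-{[tri(propan-2-yl)silyloxy]methyl}cyclohept-2-en-1-one | C=C(C)[C@@H](CC[C@@]1(C)CC=C(CO[Si](C(C)C)(C(C)C)C(C)C)C(=O)[C@@H](CC(C)=O)[C@@H]1C(OCC)OCC)O[Si](CC)(CC)CC | intermediate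
29 | (5S,6S,7S)-6-formyl-5-[(3R)-3-hydroxy-4-methylpent-4-enyl]-5-methyl-7-(2-oxopropyl)-2-{[tri(propan-2-yl)silyloxy]methyl}cyclohept-2-en-1-one | C=C(C)[C@@H](CC[C@@]1(C)CC=C(CO[Si](C(C)C)(C(C)C)C(C)C)C(=O)[C@@H](CC(C)=O)[C@@H]1C=O)O | intermediate
30 | (5S,6R,7S)-5-[(3R)-3-hydroxy-4-methylpent-4-enyl]-6-[(E)-2-iodoethenyl]-5-methyl-7-(2-oxopropyl)-2-{[tri(propan-2-yl)silyloxy]methyl}cyclohept-2-en-1-one | C=C(C)[C@@H](CC[C@@]1(C)CC=C(CO[Si](C(C)C)(C(C)C)C(C)C)C(=O)[C@@H](CC(C)=O)[C@@H]1/C=C/I)O | intermediate
31 | 3-methylbut-2-enoic acid | CC(C)=CC(=O)O | starting material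
32 | cesium 3-methylbut-2-enoate | [Cs+].CC(C)=CC(=O)[O-] | intermediate
33 | (E)-2-{(1S,2S,7S)-7-[(3R)-3-hydroxy-4-methylpent-4-enyl]-7-methyl-3-oxo-2-(2-oxopropyl)-4-{[tri(propan-2-yl)silyloxy]methyl}cyclohept-4-en-1-yl}ethenyl 3-methylbut-2-enoate | C=C(C)[C@@H](CC[C@@]1(C)CC=C(CO[Si](C(C)C)(C(C)C)C(C)C)C(=O)[C@@H](CC(C)=O)[C@@H]1/C=C/OC(=O)C=C(C)C)O | intermediate
34 | (R)-allylic methanesulfonate of 33 | C=C(C)[C@@H](CC[C@@]1(C)CC=C(CO[Si](C(C)C)(C(C)C)C(C)C)C(=O)[C@@H](CC(C)=O)[C@@H]1/C=C/OC(=O)C=C(C)C)OS(C)(=O)=O | intermediate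
35 | (E)-2-{(1S,2S,7S)-7-[(3S)-3-hydroperoxy-4-methylpent-4-enyl]-7-methyl-3-oxo-2-(2-oxopropyl)-4-{[tri(propan-2-yl)silyloxy]methyl}cyclohept-4-en-1-yl}ethenyl 3-methylbut-2-enoate | C=C(C)[C@H](CC[C@@]1(C)CC=C(CO[Si](C(C)C)(C(C)C)C(C)C)C(=O)[C@@H](CC(C)=O)[C@@H]1/C=C/OC(=O)C=C(C)C)OO | intermediate
36 | CNP0216745.1 | C=C(C)[C@H](CC[C@@]1(C)CC=C(CO)C(=O)[C@@H](CC(C)=O)[C@@H]1/C=C/OC(=O)C=C(C)C)OO | target

Total step count: 18. Longest linear sequence: 15 steps (steps 1–4 and 8–18); the diazo component (steps 5–7) is a three-step branch.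

**Steps most likely to fail**

Step 8. What may go wrong: competing cyclopropanation of the 1,1-disubstituted isopropenyl double bond of 10 by the carbenoid, which would consume the triene unproductively. The fallback would carry the side chain through the key step as the unreactive prenyl group and oxidise it afterwards. Setting out from 1, the carbocupration and coupling of step 4 (Mg; CuBr·SMe2; propyne; vinyl bromide, Pd(PPh3)4) would give (3Z)-4,8-dimethylnona-1,3,7-triene F1. Annulation with 16 under the conditions of step 8 would give the prenyl cycloheptadiene ester F2. Shi epoxidation of its only electron-rich trisubstituted double bond would give the (R)-epoxide F3, and isomerisation with Et2Al(TMP) (or Al(O-i-Pr)3 should the ester interfere) the (R)-allylic alcohol F4. Silylation with Et3SiCl would return the route at 18.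

Step 17. What may go wrong: ionisation of the allylic mesylate, with partial loss of configuration or attack of the peroxide at the terminal alkene carbon. The fallback would form the C–OO bond by an ene reaction instead of a substitution. Setting out from 33, Myers reductive transposition (2-nitrobenzenesulfonylhydrazide, PPh3, diethyl azodicarboxylate, THF, −30 → 23 °C) would convert the isopropenyl carbinol into the prenyl compound F6. Photo-oxygenation (O2, tetraphenylporphyrin, visible light, CH2Cl2, 0 °C; Schenck ene reaction) should then give 35 together with its epimer at the hydroperoxide carbon and the tertiary regioisomer, from which 35 would have to be separated by HPLC. The route is rejoined at 35.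

Step 11. What may go wrong: slow addition of the amine catalyst to the seven-membered enone and incomplete conjugation, so that the unconjugated ketone 22 accumulates or is hydroxymethylated twice at C2. The fallback would alkylate C2 through the extended enolate instead. Setting out from 23 (or its mixture with 22), deprotonation with KO-t-Bu in THF at −78 °C to the thermodynamic dienolate and C-alkylation with (triisopropylsiloxy)methyl chloride would give the 2-substituted cyclohept-3-enone F5 as a mixture of C2 epimers. DBU would move the double bond into conjugation and return the route at 25, with the silyl ether already in place.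

**Further compounds**
F1 | step 8 | (3Z)-4,8-dimethylnona-1,3,7-triene | CC(C)=CCC/C(C)=C\C=C
F2 | step 8 | ethyl (3S,4S)-3-(diethoxymethyl)-4-methyl-4-(4-methylpent-3-enyl)cyclohepta-1,5-diene-1-carboxylate | CC(C)=CCC[C@@]1(C)C=CCC(C(=O)OCC)=C[C@@H]1C(OCC)OCC
F3 | step 8 | ethyl (3S,4S)-3-(diethoxymethyl)-4-{2-[(2R)-3,3-dimethyloxiran-2-yl]ethyl}-4-methylcyclohepta-1,5-diene-1-carboxylate | CC1(C)O[C@@H]1CC[C@@]1(C)C=CCC(C(=O)OCC)=C[C@@H]1C(OCC)OCC
F4 | step 8 | ethyl (3S,4S)-3-(diethoxymethyl)-4-[(3R)-3-hydroxy-4-methylpent-4-enyl]-4-methylcyclohepta-1,5-diene-1-carboxylate | C=C(C)[C@@H](CC[C@@]1(C)C=CCC(C(=O)OCC)=C[C@@H]1C(OCC)OCC)O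
F5 | step 11 | (5S,6S)-6-(diethoxymethyl)-5-methyl-5-[(3R)-4-methyl-3-(triethylsilyloxy)pent-4-enyl]-2-{[tri(propan-2-yl)silyloxy]methyl}cyclohept-3-en-1-one (both C2 epimers) | C=C(C)[C@@H](CC[C@@]1(C)C=CC(CO[Si](C(C)C)(C(C)C)C(C)C)C(=O)C[C@@H]1C(OCC)OCC)O[Si](CC)(CC)CC
F6 | step 17 | (E)-2-{(1S,2S,7S)-7-methyl-7-(4-methylpent-3-enyl)-3-oxo-2-(2-oxopropyl)-4-{[tri(propan-2-yl)silyloxy]methyl}cyclohept-4-en-1-yl}ethenyl 3-methylbut-2-enoate | CC(C)=CCC[C@@]1(C)CC=C(CO[Si](C(C)C)(C(C)C)C(C)C)C(=O)[C@@H](CC(C)=O)[C@@H]1/C=C/OC(=O)C=C(C)C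
A1 | direct plan | (4R,5S)-3-methyl-4-[(E)-2-(trimethylsilyl)ethenyl]-5-[3-(trimethylsilyl)prop-2-ynyl]cyclopent-2-en-1-one | O=C1C=C(C)[C@@H](/C=C/[Si](C)(C)C)[C@@H]1CC#C[Si](C)(C)C
A2 | direct plan | (2S,3R,4S)-4-[3-(tert-butyldimethylsilyloxy)propyl]-4-methyl-3-[(E)-2-(trimethylsilyl)ethenyl]-2-[3-(trimethylsilyl)prop-2-ynyl]cyclopentan-1-one | CC(C)(C)[Si](C)(C)OCCC[C@@]1(C)CC(=O)[C@@H](CC#C[Si](C)(C)C)[C@@H]1/C=C/[Si](C)(C)C
A3 | direct plan | less substituted pyrrolidine enamine of A2 | CC(C)(C)[Si](C)(C)OCCC[C@@]1(C)C=C(N2CCCC2)[C@@H](CC#C[Si](C)(C)C)[C@@H]1/C=C/[Si](C)(C)C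
A4 | direct plan | methyl propiolate | C#CC(=O)OC
A5 | direct plan | methyl 2-(pyrrolidin-1-yl)cyclohepta-1,3-diene-1-carboxylate carrying the three ring substituents of A2 | CC(C)(C)[Si](C)(C)OCCC[C@@]1(C)C=CC(C(=O)OC)=C(N2CCCC2)[C@@H](CC#C[Si](C)(C)C)[C@@H]1/C=C/[Si](C)(C)C
A6 | direct plan | 2-(tert-butyldiphenylsilyloxymethyl)cyclohept-2-en-1-one carrying the same three ring substituents | CC(C)(C)[Si](C)(C)OCCC[C@@]1(C)CC=C(CO[Si](c2ccccc2)(c2ccccc2)C(C)(C)C)C(=O)[C@@H](CC#C[Si](C)(C)C)[C@@H]1/C=C/[Si](C)(C)C
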